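At 30 h I must say whether this flask has stopped, and what stands in it.

- red: solid substrate 0.030 M; run made earlier
- flask: solid substrate 0.020 M; time 30 h

red run (percent of the solid substrate charged)

| time / h | solid substrate / % | target / % |
|---|---|---|
| 0.417 | 90 | 3 |
| 1.33 | 80 | 6 |
| 2.00 | 72 | 7 |
| 3.00 | 70 | 6 |
| 5.00 | 64 | 7 |
| 6.00 | 61 | 6 |

(scatter of a reading: 2 percentage points)

- solid substrate is a solid; its amount is given per volume of the solution
- the earlier runs were read with a standard deviation of 2 percentage points
- candidate steps: starting material <-> target; target <-> isomer of the product A; solid substrate <-> starting material; isomer of the product B <-> starting material; isomer of the product A <-> isomer of the product B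
- at the start none of the solid substrate is in solution
- what has only dissolved of solid substrate counts as not reacted
- the reaction counts as stopped when no species that holds the solid substrate changes by six tenths of a point or more over the second half of the time

* why nothing more happens at 30 h, or that something still does (for what has run out or reacted, a solid counts together with what of it has only dissolved) (it is still moving / forward and back rates have come level / all of the solid substrate has reacted)
* part of the solid substrate that has turned into other species by 30 h (what has only dissolved does not count)
* target at 30 h, in percent of the solid substrate charged
* amount of target if the flask were left three thousand times as long, in percent of the solid substrate charged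

First instants: the red run starts with nothing dissolved and loses 20.0% of its solid substrate by 1.33 h. Then it loses 19 percentage points more by 6.00 h, so the loss L is slowing.

I take dissolving as pseudo-first-order in what the solution still lacks. Integrated, L climbs exponentially towards a limit with time constant τ. Then L at twice a time, divided by L at that time, is one plus exp(−t/τ). The readings give 30.0% at 3.00 h and 39.0% at 6.00 h. So τ is 2.49 h.

The limit, in molar terms, is my solution capacity C: the charge that the solution takes up in every dissolved form while solid stands beside it. The red readings, with their scatter, give C near 12.9 mM.

Middle: target in the red run stands near 1.95 mM from 2.00 h on, as a mean of those readings.

End: this flask holds 0.020 M, more than C, so I expect 35.5% to stay solid. Its time is 12.0 τ, so I reckon it level, with target at 9.75%, then and later. I put conversion under 64.5%, by the starting material, which nobody read.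

The forecast differs: it is still moving, conversion 88%, target 6%, and 4% after the long wait. Its ground: “The same drain would use up the solid in about 13–20 h”. Its target figure is the last red reading taken over.

The flask gives: forward and back rates have come level, conversion 41.1%, target 11.3%, and 11.3% after the long wait. Over the second half of the time, no share moves by more than 0.041 points, with solid substrate at 40.9%. The flask has taken up 11.8 mM, against the C of 12.9 mM from the red run.

    starting material ⇌ target (K = 0.630, k = 0.0950 min⁻¹)
    target ⇌ isomer of the product A (K = 2.40, k = 0.0870 min⁻¹)
    solid substrate ⇌ starting material, rate k3*(cs3 - [starting material]) while solid is left; crystals form when [starting material] > cs3 (solubility = 3.60 mM, k = 0.0300 min⁻¹)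
    isomer of the product B ⇌ starting material (k = 0.0820 min⁻¹)
    isomer of the product A ⇌ isomer of the product B (K = 0.0930, k = 0.0890 min⁻¹)

With 0.0080 M of solid substrate, the charge is below C, so by C I expect the solid to dissolve completely, and I reckon target at 15.1% of the charge, its red share of C. The computed neighbour ends with solid substrate at 0% and target at 19.2%.

The runs stem from a simulated flask for an exercise, noise included.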